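The runs come from a simulation from invented constants, and the scatter is random.

Slowness is what the dawn run lets me measure: it shows two slow paces, and I took both as proportional to Kat, so that their ratio holds neither Kat nor the clock.

| setting | midnight | dawn | dusk | west | south | north-east | south-west |
|---|---|---|---|---|---|---|---|
| Sub2 | 0.015 M | 0.015 M | 0.030 M | 0.015 M | 0.015 M | 0.015 M | 0.015 M |
| Kat | 0.17 µM | 0.38 µM | 0.25 µM | 0.25 µM | 0.25 µM | 0.25 µM | 0.25 µM |
| temperature | −15 °C | 10 °C | −15 °C | 10 °C | −10 °C | 30 °C |  |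
| remark | run made earlier | run made earlier | run made earlier |  |  |  | at 30 °C until 20 min, from then on at −10 °C |
| time |  |  |  | 30 min | 30 min | 30 min | 30 min |

| run | time / min | Prd / % | Sub2 / % |
|---|---|---|---|
| midnight | 5.00 | 10.8 | 47.4 |
| midnight | 6.00 | 12.7 | 44.6 |
| midnight | 10.0 | 21.9 | 35.5 |
| midnight | 15.0 | 33.7 | 23.5 |
| midnight | 30.0 | 65.9 | 0 |
| midnight | 40.0 | 81.0 | 0.2 |
| midnight | 60.0 | 91.2 | 0.3 |
| dawn | 2.50 | 23.7 | 41.4 |
| dawn | 5.00 | 51.5 | 11.6 |
| dawn | 8.00 | 78.5 | 0 |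
| dawn | 10.0 | 85.9 | 0.3 |
| dawn | 12.0 | 88.6 | 0.2 |
| dawn | 15.0 | 87.6 | 0.2 |
| dawn | 20.0 | 83.6 | 0 |
| dusk | 5.00 | 7.8 | 71.4 |
| dusk | 15.0 | 24.5 | 54.7 |
| dusk | 30.0 | 47.7 | 30.0 |
| dusk | 40.0 | 63.2 | 13.7 |
| dusk | 60.0 | 86.7 | 0.2 |

(each reading ± 0.3 percentage points)

- Sub2 is a solid; its amount is given per volume of the solution
- what may be going on: Kat -> Spx; Sub + Kat -> Prd + Kat; 2 Kat -> Zet; Sub2 <-> Sub; Kat + Prd -> Kat + Sdp
- at the start none of Sub2 is in solution
- what has only dissolved of Sub2 counts as not reacted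

- the best flask by amount of Prd, in percent of the Sub2 charged; "all alike" if 1.5 percentage points covers them all (west / south / north-east / south-west / all alike)
- amount of Prd at the end, in percent of the Sub2 charged, west
- amount of Prd at the end, in percent of the Sub2 charged, south
- amount of Prd at the end, in percent of the Sub2 charged, north-east
- amount of Prd at the end, in percent of the Sub2 charged, south-west

While Sub2 lasted at dawn, I took the climb of Prd as steady. That pace gives the making time t_m, the time to make the whole charge at it. After its highest reading Prd fell; I took Kat as fixed and read that fall as pseudo-first-order, and it gives the loss time t_l.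

t_m = 8.99 min

t_l = 107 min

Λ = t_m/t_l = 0.0841

I call Λ the loss number, the making time over the loss time. With Prd as a fraction P of the charge and Sdp as a fraction too, making at full pace at dawn's temperature gives:

Sdp = 0.5 Λ P P

That is a low figure, though: dawn's Sub2 read 0% at 8.00 min, and from there making went slower.

West stands at dawn's temperature, so I gave it dawn's Λ on a stretched clock. Its 30 min equal 19.7 min of dawn, and dawn's Prd read 83.6% at 20.0 min. That was my figure for west.

The forecast named south as best, with west 84%, south 88%, north-east 57% and south-west 68%, and it wrote: “No clear enzyme loss appears”.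

South gave most, 89.4%, against west 83.9%, north-east 70.4% and south-west 77.2%.

    Kat → Spx (k = 1.06 × 10⁻⁴ s⁻¹, Ea = 194 kJ mol⁻¹)
    Sub + Kat → Prd + Kat, rate k2*[Sub]*[Kat]/(1 + ([Sub]/Km2) + ([Sub]/Ksi2)^2) (15.5 mM, 12.8 mM, k = 44600 M⁻¹ s⁻¹, Ea = 23.0 kJ mol⁻¹)
    2 Kat → Zet (k = 1440 M⁻¹ s⁻¹, Ea = 44.0 kJ mol⁻¹)
    Sub2 ⇌ Sub, rate k4*(cs4 - [Sub]) while solid is left; crystals form when [Sub] > cs4 (solubility = 6.60 mM, k = 0.0218 s⁻¹)
    Kat + Prd → Kat + Sdp (k = 1670 M⁻¹ s⁻¹, Ea = 35.0 kJ mol⁻¹)
    (constants at 30 °C)

North-east, which the forecast had at 57%, kept 37.9% of its charged Kat at 30.0 min. In west at 15.0 min, Prd stood at 86.6%, so the loss number gives Sdp 3.15%, and the flask held 6.36%. The neighbour is north-east read at 8.0 min, with Prd 80.5%. Dawn's Λ, read at 10 °C, gives it Sdp 2.72%. That flask, at 30 °C, held 6.99%, which is 2.57 times as much.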